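You cannot read this flask off the earlier runs: neither went past 2.50 h, and neither was charged with 0.15 M of L.

all flasks: X 0.78 µM

| run | L | remark | time |
|---|---|---|---|
| amber | 0.10 M | run made earlier |  |
| grey | 0.22 M | run made earlier |  |
| flask | 0.15 M |  | 3.0 h |

- amber (time / h: J / %): 0.833: 2; 1.00: 5; 1.33: 12; 2.00: 23; 2.50: 35
- grey (time / h: J / %): 0.833: 2; 1.00: 5; 1.33: 6; 2.00: 15; 2.50: 25

(standard deviation of a reading: 2 percentage points)

- the best time, 3.0 h at the latest, for J
- the amount of J, in percent of the L charged, at that time

- what was read earlier has a scatter of 2 percentage points, one standard deviation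

At 2.50 h grey holds more J in M than amber, but a lower percentage. At one time and one charge of X, I let the percentage go as one over (K + L), with L the amount charged, which gives

K = (0.0550 M − 0.0350 M) / 10 percentage points = 0.200 M

This K is the half-saturation amount (Michaelis constant), the amount of L at which the rate stands at half its ceiling. It is a rough reading, given the scatter. Scaling amber by (K + amber's L)/(K + the flask's L) puts the flask at 30.0% at 2.50 h and 19.7% at 2.00 h. Both runs are still climbing, so I take 3.0 h.

From below, the last interval's rate merely held: 40.3%

From above, J growing as the square of time: 43.2%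

The forecast, 41% at 3 h, lies inside this bracket; it reads the runs as “so this is partial saturation”.

The flask gives 39.5% at 3.00 h, 0.80 points under the lower edge of my estimate.

    Z → G + J (k = 7360 /min)
    L + G ⇌ Z (K = 9.00 /M, k = 4.59 × 10⁵ /M/min)
    X → G (k = 0.00144 /min)
    G + J → G + E (k = 140 /M/min)

The half-life of X on its way to G, 8.0 h, is longer than the 3.0 h allowed. At 3.00 h the flask still has 77.2% of its catalyst as X, with 13.3% as G and 9.51% as Z, and its 0.0908 M of L stands below the 0.200 M I read from the runs.

For a neighbour charged with 0.26 M of L, my 0.200 M scales the flask's result to 30.0%; the computed neighbour gives 29.9%.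

Readings and results were computed for an exercise; the scatter is artificial.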